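**Strategy.** Everything rests on forging C11–C7 (lactone α-carbon to the tertiary carbinol) before the lactone exists. The feature exploited is the 1,4-relationship of O6 and the C9 carbonyl across the ten-membered ring. The desilylated macrocyclic enone closes to its 6,9-hemiketal, an 11-oxabicyclo[6.2.1]undecadiene whose ketal oxygen can only sit on the tetrahydrofuran face opposite the C5···C10 bridge. A 2-bromoallyl ketal there carries C11–C13. After oxidation of C7, an intramolecular Nozaki–Hiyama–Kishi addition closes a 2,7-dioxabicyclo[3.2.1]octane and sets C7 from C6. Ketal opening with oxidative lactonisation then unveils lactone and enone together.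

Key step: step 16

Remark on locants: target numbering is used throughout, C1=C10(Me)–C9(=O)–C8(OAng)–C7(OH)–C6(O)–C5=C4(Me)–C3–C2, with lactone carbons C11 (α), C12 (C=O), C13 (=CH2).
Assumption: the (R,R)-bisphosphoramide in step 6 is taken to deliver the (S)-carbinol at C6; if it gives the antipode, the (S,S)-catalyst is used.

Step 1
Reactants: 1 neryl acetate
Product: 2 (2Z)-3-methyl-6-oxohex-2-en-1-yl acetate
Conditions: O3 (1.0 equiv), pyridine, CH2Cl2, −78 °C; then Me2S
Reagents that add atoms: ozone, [O-][O+]=O
Why: Chemoselective ozonolysis, in which the electron-rich terminal trisubstituted alkene should react faster than the alkene deactivated by the allylic acetate, so the 2Z alkene is kept.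

Step 2
Reactants: 2 (2Z)-3-methyl-6-oxohex-2-en-1-yl acetate
Product: 3 (2Z,6Z)-7-iodo-3-methylocta-2,6-dien-1-yl acetate
Conditions: EtPPh3I, n-BuLi, THF, 0 °C; I2, −78 °C; NaHMDS, −78 °C; then 2, −78 → −20 °C
Reagents that add atoms: ethyltriphenylphosphonium iodide, CC[P+](c1ccccc1)(c1ccccc1)c1ccccc1.[I-]; iodine, II
Why: Stork–Zhao-type Wittig olefination with the α-iodo ylide should give the (Z)-2-iodo-2-alkene (iodine cis to the chain), which later fixes the C1=C10 geometry.

Step 3
Reactants: 3 (2Z,6Z)-7-iodo-3-methylocta-2,6-dien-1-yl acetate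
Product: 4 (2Z,6Z)-7-iodo-3-methylocta-2,6-dien-1-ol
Conditions: K2CO3 (cat.), MeOH, 0 °C → rt
Reagents that add atoms: none
Why: Base-catalysed transesterification (methanolysis) of the acetate, which leaves the alkenyl iodide untouched.

Step 4
Reactants: 4 (2Z,6Z)-7-iodo-3-methylocta-2,6-dien-1-ol
Product: 5 (2Z,6Z)-7-iodo-3-methylocta-2,6-dienal
Conditions: MnO2, CH2Cl2, rt
Reagents that add atoms: none
Why: Allylic alcohol oxidation with MnO2, which should give the Z-enal without Z→E isomerisation, as with nerol.

Step 5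
Reactants: 6 2,2-dimethyl-1,3-dioxan-5-one
Product: 7 2,2-dimethyl-5-(trimethylsilyloxy)-4H-1,3-dioxine
Conditions: TMSOTf, Et3N, CH2Cl2, 0 °C
Reagents that add atoms: trimethylsilyl triflate, C[Si](C)(C)OS(=O)(=O)C(F)(F)F
Why: Soft enolisation and O-silylation of the symmetric ketone, which can give only one silyl enol ether.

Step 6
Reactants: 5 (2Z,6Z)-7-iodo-3-methylocta-2,6-dienal; 7 2,2-dimethyl-5-(trimethylsilyloxy)-4H-1,3-dioxine
Product: 8 (4S)-4-[(1S,2Z,6Z)-1-hydroxy-7-iodo-3-methylocta-2,6-dien-1-yl]-2,2-dimethyl-1,3-dioxan-5-one (anti aldol; C6–OH, C7/C9 acetonide, C8 ketone)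
Conditions: SiCl4, (R,R)-Denmark bisphosphoramide (5 mol %), i-Pr2NEt (cat.), CH2Cl2, −78 °C; aq. NaHCO3
Reagents that add atoms: none
Why: Lewis-base-catalysed, SiCl4-mediated Mukaiyama aldol (Denmark), which favours conjugated aldehydes in 1,2-fashion; the cyclic (E)-enol ether should give the anti adduct through an open transition state, and the chiral phosphoramide–silicon cation sets C6 (S) and with it the sacrificial C7.

Step 7
Reactants: 8 anti aldol
Product: 9 6-O-TBS ether of 8
Conditions: TBSOTf, 2,6-lutidine, CH2Cl2, −78 °C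
Reagents that add atoms: tert-butyldimethylsilyl triflate, CC(C)(C)[Si](C)(C)OS(=O)(=O)C(F)(F)F
Why: Silylation of the secondary alcohol under weakly basic conditions at low temperature, which should avoid retro-aldol cleavage.

Step 8
Reactants: 9 6-O-TBS ether
Product: 10 4,5-cis-dioxan-5-ol (C8–OH axial, cis to the C7 side chain; O8 anti to O6 in the zigzag sense)
Conditions: L-Selectride, THF, −78 °C; H2O
Reagents that add atoms: none
Why: Substrate-controlled reduction in which the bulky hydride attacks the chair dioxanone equatorially to give the axial 4,5-cis alcohol, relaying C6/C7 to C8 in the configuration of the target.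

Step 9
Reactants: 10 4,5-cis-dioxan-5-ol; 11 angelic acid
Product: 12 8-O-angelate of 10
Conditions: 11, 2,4,6-trichlorobenzoyl chloride, Et3N, toluene, rt; then 10, 75 °C
Reagents that add atoms: none
Why: Yamaguchi esterification through the mixed anhydride without DMAP, the usual way to acylate hindered alcohols with angelic acid without isomerisation to the tiglate.

Step 10
Reactants: 12 8-O-angelate
Product: 13 acyclic 7,9-diol (6-O-TBS, 8-O-angeloyl, alkenyl iodide)
Conditions: PPTS (cat.), MeOH, rt
Reagents that add atoms: none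
Why: Acid-catalysed transketalisation removes the 1,3-dioxane acetonide, while the secondary TBS ether and the hindered ester should survive.

Step 11
Reactants: 13 7,9-diol
Product: 14 C9 aldehyde (7-OH free)
Conditions: TEMPO (cat.), PhI(OAc)2, CH2Cl2, rt
Reagents that add atoms: none
Why: TEMPO/PhI(OAc)2 oxidation, which is selective for the primary alcohol in the presence of the secondary C7 hydroxyl.

Step 12
Reactants: 14 C9 aldehyde
Product: 15 cyclodeca-1(10)Z,4Z-diene 7,9-diol (6-O-TBS, 8-O-angeloyl; both C9 epimers)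
Conditions: CrCl2, NiCl2 (cat.), DMSO/THF, 0.003 M, rt
Reagents that add atoms: none
Why: Intramolecular Nozaki–Hiyama–Kishi reaction at high dilution, in which the (Z)-alkenyl iodide adds to the aldehyde with retention of alkene geometry to close the ten-membered ring; the C9 configuration does not matter because it is oxidised next.

Step 13
Reactants: 15 macrocyclic 7,9-diol
Product: 16 macrocyclic 9-oxo enone (7-OH, 6-O-TBS, 8-O-angeloyl)
Conditions: MnO2, CH2Cl2, rt
Reagents that add atoms: none
Why: MnO2 oxidises only the allylic C9 alcohol, so both epimers converge on the enone and the saturated C7 alcohol is left.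

Step 14
Reactants: 16 macrocyclic enone; 17 2-bromoprop-2-en-1-ol
Product: 19 9-O-(2-bromoallyl) 6,9-ketal (11-oxabicyclo[6.2.1]undecadiene; 7-OH), via 6,9-hemiketal 18 (not isolated)
Conditions: CSA (cat.), 17 (excess), CH2Cl2, 4 Å MS, rt
Reagents that add atoms: none
Why: Acid-catalysed alcoholysis of the silyl ether, transannular addition of O6 to the C9 ketone and ketal exchange under thermodynamic control should give the mixed ketal as one isomer, because only the ketal oxygen anti to the C5···C10 bridge is geometrically possible.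

Step 15
Reactants: 19 2-bromoallyl ketal
Product: 20 7-ketone of 19
Conditions: Dess–Martin periodinane, NaHCO3, CH2Cl2, 0 °C → rt
Reagents that add atoms: none
Why: Buffered Dess–Martin oxidation of the remaining secondary alcohol; no 1,3-diketone arises because C9 is masked as the ketal.

Step 16
Reactants: 20 7-ketone
Product: 21 bridged ketal with the C11–C7 bond (3-methylene-2,7-dioxabicyclo[3.2.1]octane fused into the macrocycle; 7-OH, 8-O-angeloyl)
Conditions: CrCl2, NiCl2 (cat.), DMF, rt
Reagents that add atoms: none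
Why: Ni(0) inserts into the C11–Br bond, the alkenyl group is passed to Cr(III), and the alkenylchromium adds to the C7 ketone (intramolecular Nozaki–Hiyama–Kishi reaction; the closest known type is NHK cyclisation of alkenyl halides onto ketones). The closure is a 6-exo-trig addition that makes ring C7–C8–C9–O–C12–C11, the three-atom bridge of a 2,7-dioxabicyclo[3.2.1]octane. The only new stereocentre, C7, is set by the tether: the ketal oxygen on C9 lies on the tetrahydrofuran face opposite the C5···C10 bridge (fixed by C6), and a 1,3-bridge on a five-membered ring must be cis, so C11 enters anti to the C5 and C8–OAng substituents and the hydroxyl ends syn to them, as in the target. The step needs addition to the ketone in preference to the angelate, and no β-elimination of the C9 alkoxy group next to the acidic C8–H; the weakly basic, oxophilic organochromium reagent in a neutral medium should secure both. No further facial control is needed because the other face cannot be reached.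

Step 17
Reactants: 21 bridged ketal
Product: 24 target, (6S,7R,8R)-8-angeloyloxy-7-hydroxy-9-oxogermacra-1(10)Z,4Z,11(13)-trien-12,6-olide, via enone triol 22 (not isolated), via lactol 23 (not isolated)
Conditions: TFA (cat.), MeCN/H2O, rt; then TEMPO (cat.), PhI(OAc)2, same pot
Reagents that add atoms: water, O
Why: Acid opens the allylic ketal reversibly, TEMPO/PhI(OAc)2 oxidises the primary allylic alcohol of the open form, and the lactol is oxidised on to the γ-lactone (oxidative lactonisation of a 2-methylene-1,4-diol), which takes O6 out of the equilibrium and leaves the C9 enone free.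

**Compound list**
1 | neryl acetate, (2Z)-3,7-dimethylocta-2,6-dien-1-yl acetate | CC(=O)OC/C=C(/C)CCC=C(C)C | starting material
2 | (2Z)-3-methyl-6-oxohex-2-en-1-yl acetate | CC(=O)OC/C=C(/C)CCC=O | intermediate
3 | (2Z,6Z)-7-iodo-3-methylocta-2,6-dien-1-yl acetate | CC(=O)OC/C=C(/C)CC/C=C(/C)I | intermediate
4 | (2Z,6Z)-7-iodo-3-methylocta-2,6-dien-1-ol | OC/C=C(/C)CC/C=C(/C)I | intermediate
5 | (2Z,6Z)-7-iodo-3-methylocta-2,6-dienal | O=C/C=C(/C)CC/C=C(/C)I | intermediate
6 | 2,2-dimethyl-1,3-dioxan-5-one | CC1(C)OCC(=O)CO1 | starting material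
7 | 2,2-dimethyl-5-(trimethylsilyloxy)-4H-1,3-dioxine | CC1(C)OCC(O[Si](C)(C)C)=CO1 | intermediate
8 | (4S)-4-[(1S,2Z,6Z)-1-hydroxy-7-iodo-3-methylocta-2,6-dien-1-yl]-2,2-dimethyl-1,3-dioxan-5-one | O[C@@H](/C=C(/C)CC/C=C(/C)I)[C@@H]1OC(C)(C)OCC1=O | intermediate
9 | 6-O-TBS ether of 8 | CC(C)(C)[Si](C)(C)O[C@@H](/C=C(/C)CC/C=C(/C)I)[C@@H]1OC(C)(C)OCC1=O | intermediate
10 | 4,5-cis-dioxan-5-ol (C8–OH) | CC(C)(C)[Si](C)(C)O[C@@H](/C=C(/C)CC/C=C(/C)I)[C@@H]1OC(C)(C)OC[C@@H]1O | intermediate
11 | angelic acid, (2Z)-2-methylbut-2-enoic acid | C/C=C(/C)C(=O)O | starting material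
12 | 8-O-angelate of 10 | CC(C)(C)[Si](C)(C)O[C@@H](/C=C(/C)CC/C=C(/C)I)[C@@H]1OC(C)(C)OC[C@@H]1OC(=O)/C(C)=C\C | intermediate
13 | acyclic 7,9-diol, 6-O-TBS, 8-O-angeloyl | CC(C)(C)[Si](C)(C)O[C@@H](/C=C(/C)CC/C=C(/C)I)[C@H](O)[C@H](CO)OC(=O)/C(C)=C\C | intermediate
14 | C9 aldehyde | CC(C)(C)[Si](C)(C)O[C@@H](/C=C(/C)CC/C=C(/C)I)[C@H](O)[C@H](C=O)OC(=O)/C(C)=C\C | intermediate
15 | macrocyclic 7,9-diol (C9 epimers) | CC(C)(C)[Si](C)(C)O[C@H]1/C=C(/C)CC/C=C(/C)C(O)[C@H](OC(=O)/C(C)=C\C)[C@H]1O | intermediate
16 | macrocyclic 9-oxo enone, 7-OH, 6-O-TBS | CC(C)(C)[Si](C)(C)O[C@H]1/C=C(/C)CC/C=C(/C)C(=O)[C@H](OC(=O)/C(C)=C\C)[C@H]1O | intermediate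
17 | 2-bromoprop-2-en-1-ol | C=C(Br)CO | starting material
18 | 6,9-hemiketal | O[C@@]12O[C@@H](/C=C(/C)CC/C=C1/C)[C@H](O)[C@H]2OC(=O)/C(C)=C\C | intermediate
19 | 9-O-(2-bromoallyl) 6,9-ketal, 7-OH | C=C(Br)CO[C@@]12O[C@@H](/C=C(/C)CC/C=C1/C)[C@H](O)[C@H]2OC(=O)/C(C)=C\C | intermediate
20 | 7-ketone of 19 | C=C(Br)CO[C@@]12O[C@@H](/C=C(/C)CC/C=C1/C)C(=O)[C@H]2OC(=O)/C(C)=C\C | intermediate
21 | bridged ketal with C11–C7 bond | C=C1CO[C@@]23O[C@@H](/C=C(/C)CC/C=C2/C)[C@@]1(O)[C@H]3OC(=O)/C(C)=C\C | intermediate
22 | enone triol (6-OH, 7-OH, 12-OH, 9-oxo) | C=C(CO)[C@@]1(O)[C@@H](O)/C=C(/C)CC/C=C(/C)C(=O)[C@@H]1OC(=O)/C(C)=C\C | intermediate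
23 | lactol (12-hydroxy-12,6-olide) | C=C1C(O)O[C@H]2/C=C(/C)CC/C=C(/C)C(=O)[C@H](OC(=O)/C(C)=C\C)[C@@]12O | intermediate
24 | CNP0276177.1, (6S,7R,8R) | C=C1C(=O)O[C@H]2/C=C(/C)CC/C=C(/C)C(=O)[C@H](OC(=O)/C(C)=C\C)[C@@]12O | target

**Totals.** 17 steps in all; longest linear sequence 16 steps (steps 1–4 and 6–17 from neryl acetate; step 5 is the side branch).

**Steps most likely to fail**

1. Step 16 (key step). The alkenylchromium may add too slowly to the hindered ketone, so that protodehalogenation, reductive loss of the α-acyloxy group or β-elimination of the C9 alkoxy group towards a furan-3(2H)-one takes over. The fallback replaces the halide/organochromium approach by a nickel(0)-catalysed reductive alkyne–ketone cyclisation that closes the same bond and ring. It sets out from 16: CSA and propargyl alcohol should give the propargyl 6,9-ketal F1 by the same transannular ketalisation, Dess–Martin oxidation the 7-oxo propargyl ketal F2, and Ni(cod)2/PBu3/Et3SiH (oxidative cyclisation of alkyne and ketone, then σ-bond metathesis with the silane) the triethylsilyl ether F3. HF·pyridine brings the route back at 21.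

2. Step 14. The hemiketal may dehydrate to a dienyl ether, or the conjugated oxocarbenium ion may be trapped at C1, so that ketal exchange stays incomplete. The fallback avoids acid: it sets out from 16, HF·pyridine gives the hemiketal 18 as an isolated compound, and anomeric-type O-alkylation of the hemiketal hydroxyl (Cs2CO3, 2,3-dibromopropene, DMF) returns to the route at 19.

3. Step 6. The dioxanone enol ether may react sluggishly with the β,β-disubstituted Z-enal, or facial selectivity may be poor. The fallback changes from Lewis-acid activation of a preformed enol ether to enamine catalysis of the ketone itself: it sets out from 5 and 6, and (S)-proline (30 mol %) in DMF at 4 °C should give the same (S,S)-anti adduct through the Houk–List transition state, returning at 8. The enal geometry would have to be watched, since amines can isomerise Z-enals.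

**Further compounds**
F1 | step 16 | propargyl 6,9-ketal, 7-OH | C#CCO[C@@]12O[C@@H](/C=C(/C)CC/C=C1/C)[C@H](O)[C@H]2OC(=O)/C(C)=C\C
F2 | step 16 | 7-oxo propargyl ketal | C#CCO[C@@]12O[C@@H](/C=C(/C)CC/C=C1/C)C(=O)[C@H]2OC(=O)/C(C)=C\C
F3 | step 16 | 7-O-triethylsilyl ether of 21 | C=C1CO[C@@]23O[C@@H](/C=C(/C)CC/C=C2/C)[C@@]1(O[Si](CC)(CC)CC)[C@H]3OC(=O)/C(C)=C\C
F0 | step 14 | none | none
F0 | step 6 | none | none
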